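**Plan**
- Late changes are taken back first: the three phenols are unmasked last, C3=C4 comes from dehydrogenation of a chroman, and the (E)-allylic tertiary alcohol comes from a prenyl-type alkene by epoxide/selenide transposition.
- Ring A is then cut at C4a–C5 and C8–C8a. It is a 1,2,3,4-tetrasubstituted benzene whose C8 hydroxyl is para to the C5 chain and ortho to O1, the pattern left when a 2-substituted furan adds across a C4a≡C8a alkyne and the oxygen bridge opens towards C8.
- Further cuts: C4–C4a and O1–C8a (δ-lactone from a linalool-derived iodide and a cyanomethyl anion), and Cα–Cβ of the ketone arm (aldol of 2,4-dihydroxyacetophenone with furfural).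
- Forward order: the resorcinol ring is bought; the pyran ring is made first as the lactone and activated as a vicinal silyl/triflyloxy ketene acetal; ring A is closed last by cycloaddition of the strained cyclic ynol ether with the furan; side-chain transposition, dehydrogenation and deprotection follow.
- Stereochemistry: the only stereocentre, C2 (R), is the carbinol carbon of (R)-linalool, whose C–O bond is never broken; the E alkene comes from a syn selenoxide elimination.

Key step: step 10

Remark: chromene numbering (O1, C2, C3, C4, C4a, C5–C8, C8a; side chain C1'–C4') is used throughout; (R)-linalool of high enantiomeric purity is assumed to be purchasable; the silyl group is taken as SiMePh2 because lactone enolates are silylated on carbon by this chlorosilane.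

**Route**

Step 1
Reactants: 1 (R)-linalool
Product: 3 (R)-3,7-dimethyloct-6-ene-1,3-diol, via alkylborane 2 (not isolated)
Conditions: 9-BBN (2.2 equiv), THF, 0 → 23 °C; then NaOH aq., H2O2, 0 → 23 °C
Reagents that add atoms: hydrogen peroxide, OO
Why: 9-BBN should hydroborate the monosubstituted vinyl group anti-Markovnikov far faster than the trisubstituted alkene (chemoselective hydroboration–oxidation), and the oxidation does not touch the carbinol stereocentre.

Step 2
Reactants: 3 (R)-3,7-dimethyloct-6-ene-1,3-diol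
Product: 4 (R)-1-iodo-3,7-dimethyloct-6-en-3-ol
Conditions: I2, PPh3, imidazole, CH2Cl2, 0 °C, dark
Reagents that add atoms: iodine, II
Why: Appel-type iodination should activate only the primary hydroxyl, because the tertiary one is too hindered to form the alkoxyphosphonium ion.

Step 3
Reactants: 4 (R)-1-iodo-3,7-dimethyloct-6-en-3-ol
Product: 5 (S)-5-hydroxy-5,9-dimethyldec-8-enenitrile
Conditions: MeCN, n-BuLi (both in excess), THF, −78 °C; then 4, −78 → −20 °C
Reagents that add atoms: acetonitrile, CC#N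
Why: (cyanomethyl)lithium is a small, strongly nucleophilic acetate-anion equivalent that should displace the primary iodide by SN2 alkylation while the tertiary hydroxyl is carried as its lithium alkoxide, the excess of reagent suppressing dialkylation.

Step 4
Reactants: 5 (S)-5-hydroxy-5,9-dimethyldec-8-enenitrile
Product: 7 (S)-6-methyl-6-(4-methylpent-3-en-1-yl)tetrahydro-2H-pyran-2-one, via hydroxy acid 6 (not isolated)
Conditions: KOH, EtOH–H2O, reflux; then 1 M HCl to pH 3, 0 °C; toluene, 50 °C
Reagents that add atoms: potassium hydroxide, [K+].[OH-]; water, O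
Why: alkaline nitrile hydrolysis should give the δ-hydroxy carboxylate without ionising the tertiary alcohol or the alkene, and the gem-disubstituted δ-hydroxy acid should lactonise on mild acidification.

Step 5
Reactants: 7 (S)-6-methyl-6-(4-methylpent-3-en-1-yl)tetrahydro-2H-pyran-2-one
Product: 9 (6R)-6-methyl-6-(4-methylpent-3-en-1-yl)-3-[methyl(diphenyl)silyl]tetrahydro-2H-pyran-2-one, via lithium enolate 8 (not isolated)
Conditions: LiN(i-Pr)2, THF, −78 °C; then Ph2MeSiCl, −78 → 0 °C
Reagents that add atoms: chloro(methyl)diphenylsilane, C[Si](Cl)(c1ccccc1)c1ccccc1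
Why: direct C-silylation of a lactone enolate, which chloro(methyl)diphenylsilane is known to favour over O-silylation, should give the α-silyl lactone as a mixture of C3 epimers that converge in the next step.

Step 6
Reactants: 9 (6R)-6-methyl-6-(4-methylpent-3-en-1-yl)-3-[methyl(diphenyl)silyl]tetrahydro-2H-pyran-2-one
Product: 11 (R)-2-methyl-2-(4-methylpent-3-en-1-yl)-5-[methyl(diphenyl)silyl]-3,4-dihydro-2H-pyran-6-yl trifluoromethanesulfonate, via potassium enolate 10 (not isolated)
Conditions: KN(SiMe3)2, THF, −78 °C; then PhNTf2, −78 → −20 °C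
Reagents that add atoms: N-phenylbis(trifluoromethanesulfonimide), O=S(=O)(N(c1ccccc1)S(=O)(=O)C(F)(F)F)C(F)(F)F
Why: enolate O-triflation is the standard way to lactone-derived ketene acetal triflates, and since the only enolisable carbon carries the silyl group the vicinal silyl/triflate arrangement is fixed.

Step 7
Reactants: 12 2,4-dihydroxyacetophenone; 13 furfural
Product: 14 (E)-1-(2,4-dihydroxyphenyl)-3-(furan-2-yl)prop-2-en-1-one
Conditions: KOH, EtOH–H2O, 0 → 23 °C; then 1 M HCl, 0 °C
Reagents that add atoms: none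
Why: Claisen–Schmidt aldol condensation, in which the methyl ketone enolate adds to non-enolisable furfural and E1cB dehydration should give the conjugated (E)-enone.

Step 8
Reactants: 14 (E)-1-(2,4-dihydroxyphenyl)-3-(furan-2-yl)prop-2-en-1-one
Product: 15 1-(2,4-dihydroxyphenyl)-3-(furan-2-yl)propan-1-one
Conditions: H2 (3 atm), RhCl(PPh3)3 (cat.), THF–EtOH, 40 °C
Reagents that add atoms: none
Why: homogeneous hydrogenation with RhCl(PPh3)3 should saturate the disubstituted enone C=C and leave the furan ring and the aryl ketone untouched.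

Step 9
Reactants: 15 1-(2,4-dihydroxyphenyl)-3-(furan-2-yl)propan-1-one
Product: 16 4-[3-(furan-2-yl)propanoyl]-1,3-phenylene bis(2,2-dimethylpropanoate)
Conditions: t-BuCOCl, Et3N, DMAP (cat.), CH2Cl2, 0 → 23 °C
Reagents that add atoms: pivaloyl chloride, CC(C)(C)C(Cl)=O
Why: DMAP-catalysed acylation should cap both phenols (the chelated ortho one included) as hindered pivalates, which tolerate fluoride, cannot add to a strained alkyne and can be removed together at the end.

Step 10
Reactants: 11 (R)-2-methyl-2-(4-methylpent-3-en-1-yl)-5-[methyl(diphenyl)silyl]-3,4-dihydro-2H-pyran-6-yl trifluoromethanesulfonate; 16 4-[3-(furan-2-yl)propanoyl]-1,3-phenylene bis(2,2-dimethylpropanoate)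
Product: 19 4-{3-[(2R)-8-hydroxy-2-methyl-2-(4-methylpent-3-en-1-yl)chroman-5-yl]propanoyl}-1,3-phenylene bis(2,2-dimethylpropanoate), via cyclic ynol ether 17 (not isolated), via oxanorbornadiene 18 (not isolated)
Conditions: CsF, MeCN, 23 °C (16 in excess); then TsOH·H2O (cat.), CH2Cl2, 0 °C
Reagents that add atoms: none
Why: Proposed new method: fluoride attack at silicon and 1,2-loss of triflate should give the strained six-membered ynol ether 17, the closest known reactions being the CsF generation of cyclohexyne and 3,4-oxacyclohexyne from silyl triflates and their trapping by furans. The alkyne should add to the furan ring of 16 in a concerted, asynchronous [4+2] cycloaddition, which closes ring A by forming C4a–C5 and C8–C8a in one intermolecular event and gives the 7-oxanorbornadiene 18. Catalytic acid should then ionise the bridge C5–O bond, because that cation is tertiary and is stabilised by O1 through the C4a=C8a enol ether, and loss of the C8 proton aromatises ring A with the bridge oxygen left as the C8 hydroxyl (the known acid isomerisation of 7-oxanorbornadienes to phenols). No lasting stereocentre is created, since the two bridgehead centres of 18 vanish on aromatisation and C2 is remote from every bond change. The step needs the unsubstituted furan α-carbon to bond to C8a: O1 makes C8a the electrophilic end of the strained triple bond, which should pair with the more nucleophilic and less hindered unsubstituted α-carbon, while the pivalates keep the phenols out of the reaction.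

Step 11
Reactants: 19 4-{3-[(2R)-8-hydroxy-2-methyl-2-(4-methylpent-3-en-1-yl)chroman-5-yl]propanoyl}-1,3-phenylene bis(2,2-dimethylpropanoate)
Product: 20 (2R)-5-{3-[2,4-bis(pivaloyloxy)phenyl]-3-oxopropyl}-2-methyl-2-(4-methylpent-3-en-1-yl)chroman-8-yl pivalate
Conditions: t-BuCOCl, Et3N, DMAP (cat.), CH2Cl2, 0 → 23 °C
Reagents that add atoms: pivaloyl chloride, CC(C)(C)C(Cl)=O
Why: acylation of the C8 phenol should protect the electron-rich catechol monoether ring from the peracid and selenium oxidants and remove the para-oxygen activation of the C5 benzylic methylene before the DDQ step.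

Step 12
Reactants: 20 (2R)-5-{3-[2,4-bis(pivaloyloxy)phenyl]-3-oxopropyl}-2-methyl-2-(4-methylpent-3-en-1-yl)chroman-8-yl pivalate
Product: 21 (2S)-5-{3-[2,4-bis(pivaloyloxy)phenyl]-3-oxopropyl}-2-[2-(3,3-dimethyloxiran-2-yl)ethyl]-2-methylchroman-8-yl pivalate
Conditions: mCPBA, NaHCO3, CH2Cl2, 0 °C
Reagents that add atoms: 3-chloroperbenzoic acid, O=C(OO)c1cccc(Cl)c1
Why: Prilezhaev epoxidation should take place at the only electron-rich alkene, and both epimers at the new oxirane carbon can be used because that centre becomes sp2 in the next step.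

Step 13
Reactants: 21 (2S)-5-{3-[2,4-bis(pivaloyloxy)phenyl]-3-oxopropyl}-2-[2-(3,3-dimethyloxiran-2-yl)ethyl]-2-methylchroman-8-yl pivalate
Product: 24 (2S)-5-{3-[2,4-bis(pivaloyloxy)phenyl]-3-oxopropyl}-2-[(2E)-4-hydroxy-4-methylpent-2-en-1-yl]-2-methylchroman-8-yl pivalate, via hydroxy selenide 22 (not isolated), via selenoxide 23 (not isolated)
Conditions: (PhSe)2, NaBH4 (no excess), EtOH, 23 → 60 °C; then H2O2 (30% aq.), pyridine, THF, 0 → 23 °C
Reagents that add atoms: none
Why: in this Sharpless-type epoxide-to-allylic-alcohol transposition the selenide should open the epoxide by SN2 at the less hindered secondary carbon C3', and the selenoxide can undergo syn elimination only towards C2' because C4' bears no hydrogen, which should give the (E)-allylic tertiary alcohol.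

Step 14
Reactants: 24 (2S)-5-{3-[2,4-bis(pivaloyloxy)phenyl]-3-oxopropyl}-2-[(2E)-4-hydroxy-4-methylpent-2-en-1-yl]-2-methylchroman-8-yl pivalate
Product: 25 (2R)-5-{3-[2,4-bis(pivaloyloxy)phenyl]-3-oxopropyl}-2-[(2E)-4-hydroxy-4-methylpent-2-en-1-yl]-2-methyl-2H-chromen-8-yl pivalate
Conditions: DDQ, benzene, reflux
Reagents that add atoms: none
Why: in this DDQ dehydrogenation of a chroman to a 2H-chromene, hydride should be abstracted from C4, whose benzylic cation is stabilised by the ortho ring oxygen O1, and loss of a C3 proton gives C3=C4, whereas the C5 benzylic methylene has only an acylated para oxygen and the tertiary alcohol cannot be oxidised.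

Step 15
Reactants: 25 (2R)-5-{3-[2,4-bis(pivaloyloxy)phenyl]-3-oxopropyl}-2-[(2E)-4-hydroxy-4-methylpent-2-en-1-yl]-2-methyl-2H-chromen-8-yl pivalate
Product: 26 1-(2,4-dihydroxyphenyl)-3-{(2R)-8-hydroxy-2-[(2E)-4-hydroxy-4-methylpent-2-en-1-yl]-2-methyl-2H-chromen-5-yl}propan-1-one
Conditions: K2CO3, MeOH (degassed), 23 → 40 °C; then aq. NH4Cl
Reagents that add atoms: none
Why: base-catalysed methanolysis (transesterification) should cleave the three aryl pivalates under conditions that spare the acid-sensitive tertiary allylic alcohol, the chromene and the ketone.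

**Compound list**

1 | (R)-linalool | CC(C)=CCC[C@](O)(C)C=C | starting material
2 | 9-[(3S)-3-hydroxy-3,7-dimethyloct-6-en-1-yl]-9-borabicyclo[3.3.1]nonane (formed in the flask, may be carried as its O-borinate) | CC(C)=CCC[C@](O)(C)CCB1C2CCCC1CCC2 | intermediate
3 | (R)-3,7-dimethyloct-6-ene-1,3-diol | CC(C)=CCC[C@](O)(C)CCO | intermediate
4 | (R)-1-iodo-3,7-dimethyloct-6-en-3-ol | CC(C)=CCC[C@](O)(C)CCI | intermediate
5 | (S)-5-hydroxy-5,9-dimethyldec-8-enenitrile | CC(C)=CCC[C@](O)(C)CCCC#N | intermediate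
6 | (S)-5-hydroxy-5,9-dimethyldec-8-enoic acid (formed in the flask) | CC(C)=CCC[C@](O)(C)CCCC(=O)O | intermediate
7 | (S)-6-methyl-6-(4-methylpent-3-en-1-yl)tetrahydro-2H-pyran-2-one | CC(C)=CCC[C@]1(C)CCCC(=O)O1 | intermediate
8 | lithium (R)-2-methyl-2-(4-methylpent-3-en-1-yl)-3,4-dihydro-2H-pyran-6-olate (formed in the flask) | CC(C)=CCC[C@]1(C)CCC=C([O-])O1.[Li+] | intermediate
9 | (6R)-6-methyl-6-(4-methylpent-3-en-1-yl)-3-[methyl(diphenyl)silyl]tetrahydro-2H-pyran-2-one, both C3 epimers | CC(C)=CCC[C@]1(C)CCC([Si](C)(c2ccccc2)c2ccccc2)C(=O)O1 | intermediate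
10 | potassium (R)-2-methyl-2-(4-methylpent-3-en-1-yl)-5-[methyl(diphenyl)silyl]-3,4-dihydro-2H-pyran-6-olate (formed in the flask) | CC(C)=CCC[C@]1(C)CCC([Si](C)(c2ccccc2)c2ccccc2)=C([O-])O1.[K+] | intermediate
11 | (R)-2-methyl-2-(4-methylpent-3-en-1-yl)-5-[methyl(diphenyl)silyl]-3,4-dihydro-2H-pyran-6-yl trifluoromethanesulfonate | CC(C)=CCC[C@]1(C)CCC([Si](C)(c2ccccc2)c2ccccc2)=C(OS(=O)(=O)C(F)(F)F)O1 | intermediate
12 | 2,4-dihydroxyacetophenone | CC(=O)c1ccc(O)cc1O | starting material
13 | furfural | O=Cc1ccco1 | starting material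
14 | (E)-1-(2,4-dihydroxyphenyl)-3-(furan-2-yl)prop-2-en-1-one | O=C(/C=C/c1ccco1)c1ccc(O)cc1O | intermediate
15 | 1-(2,4-dihydroxyphenyl)-3-(furan-2-yl)propan-1-one | O=C(CCc1ccco1)c1ccc(O)cc1O | intermediate
16 | 4-[3-(furan-2-yl)propanoyl]-1,3-phenylene bis(2,2-dimethylpropanoate) | O=C(CCc1ccco1)c1ccc(OC(=O)C(C)(C)C)cc1OC(=O)C(C)(C)C | intermediate
17 | (R)-2-methyl-2-(4-methylpent-3-en-1-yl)-5,6-didehydro-3,4-dihydro-2H-pyran (strained cyclic ynol ether, formed in the flask) | CC(C)=CCC[C@]1(C)CCC#CO1 | intermediate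
18 | 4-{3-[(2R)-2-methyl-2-(4-methylpent-3-en-1-yl)-3,4-dihydro-2H-5,8-epoxychromen-5(8H)-yl]propanoyl}-1,3-phenylene bis(2,2-dimethylpropanoate), both bridge diastereomers (formed in the flask) | CC(C)=CCC[C@]1(C)CCC2=C(O1)C3C=CC2(CCC(=O)c4ccc(OC(=O)C(C)(C)C)cc4OC(=O)C(C)(C)C)O3 | intermediate
19 | 4-{3-[(2R)-8-hydroxy-2-methyl-2-(4-methylpent-3-en-1-yl)chroman-5-yl]propanoyl}-1,3-phenylene bis(2,2-dimethylpropanoate) | CC(C)=CCC[C@]1(C)CCc2c(CCC(=O)c3ccc(OC(=O)C(C)(C)C)cc3OC(=O)C(C)(C)C)ccc(O)c2O1 | intermediate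
20 | (2R)-5-{3-[2,4-bis(pivaloyloxy)phenyl]-3-oxopropyl}-2-methyl-2-(4-methylpent-3-en-1-yl)chroman-8-yl pivalate | CC(C)=CCC[C@]1(C)CCc2c(CCC(=O)c3ccc(OC(=O)C(C)(C)C)cc3OC(=O)C(C)(C)C)ccc(OC(=O)C(C)(C)C)c2O1 | intermediate
21 | (2S)-5-{3-[2,4-bis(pivaloyloxy)phenyl]-3-oxopropyl}-2-[2-(3,3-dimethyloxiran-2-yl)ethyl]-2-methylchroman-8-yl pivalate, both epimers at the oxirane carbon | CC1(C)OC1CC[C@]2(C)CCc3c(CCC(=O)c4ccc(OC(=O)C(C)(C)C)cc4OC(=O)C(C)(C)C)ccc(OC(=O)C(C)(C)C)c3O2 | intermediate
22 | (2S)-5-{3-[2,4-bis(pivaloyloxy)phenyl]-3-oxopropyl}-2-[4-hydroxy-4-methyl-3-(phenylselanyl)pentyl]-2-methylchroman-8-yl pivalate, both C3' epimers (formed in the flask) | CC(C)(O)C([Se]c1ccccc1)CC[C@]2(C)CCc3c(CCC(=O)c4ccc(OC(=O)C(C)(C)C)cc4OC(=O)C(C)(C)C)ccc(OC(=O)C(C)(C)C)c3O2 | intermediate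
23 | selenoxide of 22, (2S), mixture of isomers at C3' and selenium (formed in the flask) | CC(C)(O)C([Se](=O)c1ccccc1)CC[C@]2(C)CCc3c(CCC(=O)c4ccc(OC(=O)C(C)(C)C)cc4OC(=O)C(C)(C)C)ccc(OC(=O)C(C)(C)C)c3O2 | intermediate
24 | (2S)-5-{3-[2,4-bis(pivaloyloxy)phenyl]-3-oxopropyl}-2-[(2E)-4-hydroxy-4-methylpent-2-en-1-yl]-2-methylchroman-8-yl pivalate | CC(C)(O)/C=C/C[C@]1(C)CCc2c(CCC(=O)c3ccc(OC(=O)C(C)(C)C)cc3OC(=O)C(C)(C)C)ccc(OC(=O)C(C)(C)C)c2O1 | intermediate
25 | (2R)-5-{3-[2,4-bis(pivaloyloxy)phenyl]-3-oxopropyl}-2-[(2E)-4-hydroxy-4-methylpent-2-en-1-yl]-2-methyl-2H-chromen-8-yl pivalate | CC(C)(O)/C=C/C[C@]1(C)C=Cc2c(CCC(=O)c3ccc(OC(=O)C(C)(C)C)cc3OC(=O)C(C)(C)C)ccc(OC(=O)C(C)(C)C)c2O1 | intermediate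
26 | 1-(2,4-dihydroxyphenyl)-3-{(2R)-8-hydroxy-2-[(2E)-4-hydroxy-4-methylpent-2-en-1-yl]-2-methyl-2H-chromen-5-yl}propan-1-one (CNP0311864.1) | CC(C)(O)/C=C/C[C@]1(C)C=Cc2c(CCC(=O)c3ccc(O)cc3O)ccc(O)c2O1 | target

**Step count and risks**

Total steps: 15. Longest linear sequence: 12 (steps 1–6 and 10–15); steps 7–9 form the furan branch.

Steps most likely to fail:

1. Step 10 (the new benzannulation). Fluoride may attack the sulfonyl sulfur instead of silicon and return the lactone enolate, the short-lived ynol ether may oligomerise or add to the ketone, or the cycloaddition may run with poor regioselectivity so that C8a bonds to the substituted furan carbon. The fallback builds the pyran ring onto a purchased benzene ring by known cross-coupling chemistry and keeps linalool as the source of C2. It sets out from the alkylborane 2 of step 1 and returns to the route at 20.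
   - Borane 2, after hydrolysis of excess hydride, would be coupled with commercial 2-bromo-3-hydroxy-4-methoxybenzaldehyde in a B-alkyl Suzuki–Miyaura reaction (PdCl2(dppf), K3PO4, DMF–H2O, 60 °C) to give 3-hydroxy-2-[(3R)-3-hydroxy-3,7-dimethyloct-6-en-1-yl]-4-methoxybenzaldehyde F1.
   - Selective sulfonylation of the phenol (PhNTf2, K2CO3, THF) would give 3-formyl-2-[(3R)-3-hydroxy-3,7-dimethyloct-6-en-1-yl]-6-methoxyphenyl trifluoromethanesulfonate F2.
   - Palladium-catalysed intramolecular C–O coupling of the tertiary alcohol (Pd(OAc)2, 2-(di-tert-butylphosphino)-1,1'-binaphthyl, K3PO4, toluene, 80 °C) would close the pyran ring with retention at the carbinol carbon to give (R)-8-methoxy-2-methyl-2-(4-methylpent-3-en-1-yl)chromane-5-carbaldehyde F3.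
   - Claisen–Schmidt condensation of F3 with 12 (KOH, EtOH) would give (E)-1-(2,4-dihydroxyphenyl)-3-[(2R)-8-methoxy-2-methyl-2-(4-methylpent-3-en-1-yl)chroman-5-yl]prop-2-en-1-one F4.
   - Hydrogenation with RhCl(PPh3)3, which leaves the trisubstituted alkene alone, would give 1-(2,4-dihydroxyphenyl)-3-[(2R)-8-methoxy-2-methyl-2-(4-methylpent-3-en-1-yl)chroman-5-yl]propan-1-one F5.
   - Demethylation with NaSEt in DMF at 130 °C would give 1-(2,4-dihydroxyphenyl)-3-[(2R)-8-hydroxy-2-methyl-2-(4-methylpent-3-en-1-yl)chroman-5-yl]propan-1-one F6.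
   - Exhaustive pivaloylation (t-BuCOCl, Et3N, DMAP) would then give 20.

2. Step 14 (DDQ dehydrogenation). Hydride abstraction at C4 may be too slow on the acyloxy-substituted ring, so that dehydrogenation of the CH2–CH2 unit beside the ketone or oxidation at the C5 benzylic methylene competes. The fallback replaces hydride abstraction by radical C–H bromination and base-induced elimination. It sets out from 24 and returns at 25: NBS with AIBN in PhCF3 at 80 °C would brominate the benzylic C4 position to give (2R)-4-bromo-5-{3-[2,4-bis(pivaloyloxy)phenyl]-3-oxopropyl}-2-[(2E)-4-hydroxy-4-methylpent-2-en-1-yl]-2-methylchroman-8-yl pivalate F7 (both C4 epimers), and DBU in THF would remove HBr across C3–C4 to give 25.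

3. Step 13 (selenide opening and selenoxide elimination). The aryl pivalates may undergo ethanolysis in the basic selenide medium, residual borohydride may reduce the ketone, or perseleninic acid may over-oxidise during the elimination. The fallback reaches the allylic alcohol by an ene reaction of singlet oxygen and omits the epoxide 21. It sets out from 20 and returns at 24: sensitised photooxygenation (O2, tetraphenylporphyrin, visible light, CH2Cl2, 0 °C) would give (2S)-5-{3-[2,4-bis(pivaloyloxy)phenyl]-3-oxopropyl}-2-[(2E)-4-hydroperoxy-4-methylpent-2-en-1-yl]-2-methylchroman-8-yl pivalate F8 together with its secondary regioisomer, and reduction with PPh3 followed by chromatographic removal of the isomeric alcohol would give 24.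

Further compounds
F1 | step 10 | 3-hydroxy-2-[(3R)-3-hydroxy-3,7-dimethyloct-6-en-1-yl]-4-methoxybenzaldehyde | CC(C)=CCC[C@](O)(C)CCc1c(C=O)ccc(OC)c1O
F2 | step 10 | 3-formyl-2-[(3R)-3-hydroxy-3,7-dimethyloct-6-en-1-yl]-6-methoxyphenyl trifluoromethanesulfonate | CC(C)=CCC[C@](O)(C)CCc1c(C=O)ccc(OC)c1OS(=O)(=O)C(F)(F)F
F3 | step 10 | (R)-8-methoxy-2-methyl-2-(4-methylpent-3-en-1-yl)chromane-5-carbaldehyde | CC(C)=CCC[C@]1(C)CCc2c(C=O)ccc(OC)c2O1
F4 | step 10 | (E)-1-(2,4-dihydroxyphenyl)-3-[(2R)-8-methoxy-2-methyl-2-(4-methylpent-3-en-1-yl)chroman-5-yl]prop-2-en-1-one | CC(C)=CCC[C@]1(C)CCc2c(/C=C/C(=O)c3ccc(O)cc3O)ccc(OC)c2O1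
F5 | step 10 | 1-(2,4-dihydroxyphenyl)-3-[(2R)-8-methoxy-2-methyl-2-(4-methylpent-3-en-1-yl)chroman-5-yl]propan-1-one | CC(C)=CCC[C@]1(C)CCc2c(CCC(=O)c3ccc(O)cc3O)ccc(OC)c2O1
F6 | step 10 | 1-(2,4-dihydroxyphenyl)-3-[(2R)-8-hydroxy-2-methyl-2-(4-methylpent-3-en-1-yl)chroman-5-yl]propan-1-one | CC(C)=CCC[C@]1(C)CCc2c(CCC(=O)c3ccc(O)cc3O)ccc(O)c2O1
F7 | step 14 | (2R)-4-bromo-5-{3-[2,4-bis(pivaloyloxy)phenyl]-3-oxopropyl}-2-[(2E)-4-hydroxy-4-methylpent-2-en-1-yl]-2-methylchroman-8-yl pivalate | CC(C)(O)/C=C/C[C@]1(C)CC(Br)c2c(CCC(=O)c3ccc(OC(=O)C(C)(C)C)cc3OC(=O)C(C)(C)C)ccc(OC(=O)C(C)(C)C)c2O1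
F8 | step 13 | (2S)-5-{3-[2,4-bis(pivaloyloxy)phenyl]-3-oxopropyl}-2-[(2E)-4-hydroperoxy-4-methylpent-2-en-1-yl]-2-methylchroman-8-yl pivalate | CC(C)(OO)/C=C/C[C@]1(C)CCc2c(CCC(=O)c3ccc(OC(=O)C(C)(C)C)cc3OC(=O)C(C)(C)C)ccc(OC(=O)C(C)(C)C)c2O1
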